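(The readings were computed from invented constants; scatter was added.)

The constants of these steps are not given, so I reckon from the runs and carry one number out of them.

| flask | starting material | coupling partner | protic impurity | temperature | remark | time |
|---|---|---|---|---|---|---|
| winter | 3.6 mM | 12 mM | 1 mM | 20 °C | run made earlier |  |
| noon | 5.4 mM | 12 mM | 1 mM | 35 °C | run made earlier |  |
| autumn | 9.6 mM | 12 mM | 1 mM | 20 °C | run made earlier |  |
| theta | 10 mM | 12.0 mM | 1.00 mM | 35 °C |  | 40 min |
| eta | 3.0 mM | 12.0 mM | 1.00 mM | 35 °C |  | 10 min |

- winter (time / min: target / %): 5.00: 2.8; 10.0: 9.7; 25.0: 16.0; 60.0: 22.9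
- noon (time / min: target / %): 8.00: 18.5; 15.0: 22.9; 20.0: 24.1; 30.0: 27.0
- autumn (time / min: target / %): 5.00: 2.6; 10.0: 8.7; 25.0: 14.0; 60.0: 18.9

(standard deviation of a reading: 1 percentage point)

- the numbers in the tables scatter with a standard deviation of 1 percentage point
- steps under discussion: starting material + coupling partner -> target; starting material + 2 coupling partner -> side product; starting material + protic impurity -> quenched substrate; coupling partner -> decomposed reagent; 2 coupling partner -> self-condensation product

* which one finishes higher in amount of target, in percent of the starting material charged ("neither" within 2 percentage points) (theta / eta / neither)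
* amount of target at the end, in percent of the starting material charged, theta
* amount of target at the end, in percent of the starting material charged, eta

1. Both new flasks stand at 35 °C, so I draw the curve of the noon run first. Target reaches 18.5% by 8.00 min, then gains 4.4 percentage points up to 15.0 min. On that slope it stands at 19.8% at 10 min.

2. The knee: from 15.0 min to 30.0 min it gains 4.1 points. The slope therefore falls by a factor 2.30 across 11.0 min, a decay time of 13.2 min.

3. The level: with that decay, I put the noon curve at 28.1% at 40 min, running into about 29.0%.

4. Autumn and winter differ in loading. Summed over 4 readings, autumn gives 0.860 of the winter target. That makes the loading penalty, the fall in ln(target percent) per mM of starting material charged, 0.0252 mM⁻¹. I assume it holds at 35 °C.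

5. From noon's 5.4 mM, theta at 10 mM takes a factor 0.891, giving 25.0%. Eta at 3.0 mM takes 1.06, giving 21.0%. I expect theta higher, beyond the margin.

6. The forecast says theta, with 25% and 21.5%: “Theta's extra time outweighs its loading penalty”. Its eta figure stands above mine.

7. The flasks give 25.0% for theta and 20.6% for eta, so theta finishes higher, as the forecast said.

    starting material + coupling partner → target (k = 3.70 M⁻¹ min⁻¹, Ea = 64.0 kJ mol⁻¹)
    starting material + 2 coupling partner → side product (k = 400 M⁻² min⁻¹, Ea = 42.0 kJ mol⁻¹)
    starting material + protic impurity → quenched substrate (k = 7.10 M⁻¹ min⁻¹, Ea = 43.0 kJ mol⁻¹)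
    coupling partner → decomposed reagent (k = 0.0460 min⁻¹, Ea = 84.0 kJ mol⁻¹)
    2 coupling partner → self-condensation product (k = 1.90 M⁻¹ min⁻¹, Ea = 67.0 kJ mol⁻¹)
    (constants at 35 °C)

At 40 min theta holds 52% of its starting material beside 2.6% of its coupling partner, the limiting reagent there, while eta at 10 min keeps 39%. Dividing theta's result by its loading factor gives 28.1% for noon's loading, and the noon flask taken to 40 min stands at 28.8%.

8. Eta left until 40 min: the noon curve at that time with eta's factor gives 29.8%, and that flask gives 30.9%.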